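**Retrosynthetic overview**
- The only disconnection is the C7 aryl–O–CH2 bond of the prenyl ether. It leads back to (+)-taxifolin 1, to phenylboronic acid 2 as an in-flask mask for the catechol, and to prenyl bromide 3.
- No ring of the target is built: the chromanone (A/C) and the catechol ring (B) come intact from 1. The only ring formed is the transient dioxaborole of 4 and 5, which is opened again on work-up to release 6.
- Both stereocentres (2R,3R, trans) are bought with 1 and are never touched.

Assumption: bulk natural (+)-(2R,3R)-taxifolin (dihydroquercetin from larch wood) counts as a cheap commercial starting material; since the route then has a single step, the risk section can name only that step.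

**Step 1**
Reactants: 1 (+)-taxifolin; 2 phenylboronic acid; 3 prenyl bromide
Product: 6 7-O-prenyl-(+)-taxifolin [(2R,3R)-2-(3,4-dihydroxyphenyl)-3,5-dihydroxy-7-(3-methylbut-2-enyloxy)chroman-4-one], via taxifolin 3',4'-O-phenylboronate 4 (not isolated), via 7-O-prenyltaxifolin 3',4'-O-phenylboronate 5 (not isolated)
Conditions: PhB(OH)2 (1.05 eq), 4 Å MS, DMF, rt, 1 h; then K2CO3 (1.1 eq), prenyl bromide (1.1 eq), 0 °C → rt, Ar, 8 h; then aq. citric acid/EtOAc, D-sorbitol/NaHCO3 wash
Reagents that add atoms: prenyl bromide (compound 3), CC(C)=CCBr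
Why: Proposed new method: a one-pot boronic-acid-templated Williamson etherification, in which PhB(OH)2 condenses with the only 1,2-diol of 1 (the 3',4'-catechol) to the neutral dioxaborole 4, so the single equivalent of K2CO3 ionises only the most acidic remaining hydroxyl (7-OH, pKa about 7.4; 5-OH is hydrogen-bonded to C4=O and 3-OH is an alcohol) and the 7-phenoxide displaces bromide from prenyl bromide by SN2 to give 5, whose labile B–O bonds hydrolyse on aqueous work-up; the mask also blocks catechol O-alkylation, autoxidation and the 4'-phenoxide/quinone-methide ring opening that would epimerise C2, so the 2R,3R centres of 1 are carried through unchanged and no new stereocentre is formed; the closest known reaction types are the Williamson 7-O-alkylation of 5,7-dihydroxyflavanones and the transient borate/arylboronate protection of catechols and cis-diols in selective alkylation or acylation, which has not been shown as a one-pot mask–allylate–unmask sequence on a base-sensitive trans-dihydroflavonol.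

**Compound list**
1 | (+)-taxifolin, (2R,3R)-2-(3,4-dihydroxyphenyl)-3,5,7-trihydroxychroman-4-one | Oc1cc(O)c2c(c1)O[C@H](c1ccc(O)c(O)c1)[C@@H](O)C2=O | starting material
2 | phenylboronic acid | OB(O)c1ccccc1 | starting material
3 | prenyl bromide (1-bromo-3-methylbut-2-ene) | CC(C)=CCBr | starting material
4 | taxifolin 3',4'-O-phenylboronate, (2R,3R)-3,5,7-trihydroxy-2-(2-phenyl-1,3,2-benzodioxaborol-5-yl)chroman-4-one | Oc1cc(O)c2c(c1)O[C@H](c1ccc3OB(c4ccccc4)Oc3c1)[C@@H](O)C2=O | intermediate
5 | 7-O-prenyltaxifolin 3',4'-O-phenylboronate, (2R,3R)-3,5-dihydroxy-7-(3-methylbut-2-enyloxy)-2-(2-phenyl-1,3,2-benzodioxaborol-5-yl)chroman-4-one | CC(C)=CCOc1cc(O)c2c(c1)O[C@H](c1ccc3OB(c4ccccc4)Oc3c1)[C@@H](O)C2=O | intermediate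
6 | 7-O-prenyl-(+)-taxifolin, (2R,3R)-2-(3,4-dihydroxyphenyl)-3,5-dihydroxy-7-(3-methylbut-2-enyloxy)chroman-4-one | CC(C)=CCOc1cc(O)c2c(c1)O[C@H](c1ccc(O)c(O)c1)[C@@H](O)C2=O | target

**Totals**
Total step count: 1. Longest linear sequence: 1 step.

**Steps most likely to fail**
The route has one step, so the list has one entry.

Step 1 (the proposed new step) can fail in three ways:
- The 7-phenoxide or carbonate may bind the Lewis-acidic boron of 4 and slow the alkylation.
- The masking may be incomplete, giving 4'-O- or 7,4'-di-O-prenyl ethers.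
- The base may epimerise C2/C3 or, with air, oxidise the product to the flavonol. Epimerisation would show as loss of the trans coupling J(H2,H3) of about 11–12 Hz.

Fallback for step 1 (known chemistry, covalent protection in place of the transient mask) sets out from 1 and comes back to the route at 6. Peracetylation of 1 with Ac2O/pyridine (cat. DMAP, 0 °C → rt) gives (2R,3R)-taxifolin pentaacetate F1. Thiophenol with imidazole in NMP at 0 °C removes only the most electrophilic 7-O-acetyl group, as established for flavonoid peracetates, and gives 3,5,3',4'-tetra-O-acetyl-(2R,3R)-taxifolin F2. The single free phenol of F2 is etherified under neutral Mitsunobu conditions (commercial prenol, PPh3, DIAD, THF, 0 °C → rt) to 7-O-prenyl-3,5,3',4'-tetra-O-acetyl-(2R,3R)-taxifolin F3. Ammonolysis of F3 (7 M NH3 in MeOH, 0 °C, Ar) removes the four acetates and gives 6. No free catechol or phenoxide base is present at the C–O bond-forming stage, so regiochemistry is fixed by the protecting-group pattern.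

**Further compounds**
F1 | step 1 | (2R,3R)-taxifolin 3,5,7,3',4'-penta-O-acetate | CC(=O)Oc1cc(OC(C)=O)c2c(c1)O[C@H](c1ccc(OC(C)=O)c(OC(C)=O)c1)[C@@H](OC(C)=O)C2=O
F2 | step 1 | 3,5,3',4'-tetra-O-acetyl-(2R,3R)-taxifolin (7-OH free) | Oc1cc(OC(C)=O)c2c(c1)O[C@H](c1ccc(OC(C)=O)c(OC(C)=O)c1)[C@@H](OC(C)=O)C2=O
F3 | step 1 | 7-O-prenyl-3,5,3',4'-tetra-O-acetyl-(2R,3R)-taxifolin | CC(C)=CCOc1cc(OC(C)=O)c2c(c1)O[C@H](c1ccc(OC(C)=O)c(OC(C)=O)c1)[C@@H](OC(C)=O)C2=O
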